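**Plan**

- Ring numbering used throughout: C1 (C=O), C2=C3, C4 (OMe), C5, C6 (quaternary, bearing the allyl group and the aroylethyl arm).
- Retrosynthetic cuts: C2=C3 goes back to a C2 carbinol; C2–C3 and C4–OMe are then cut together (Prins closure with methanol capture), opening the ring to a gem-diallyl 1,2-keto aldehyde. Further cuts are C1–C2 (dithiane anion plus lactone), aryl–C(=O) (Grignard) and both C6–allyl bonds (lactone enolate).
- Enabling feature: C6 carries two CH2–C(sp2) arms, the free allyl group and the ring path C5–C4–C3. C3–C4–C5 is therefore a second allyl group in disguise, and C6 is not a stereocentre in the diallyl precursor.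
- Forward order: diallylation of (S)-β-methyl-γ-butyrolactone, lactone opening by 2-lithio-1,3-dithiane, conversion of the CH2OH end into the aryl ketone, unmasking of the keto aldehyde, closure of the only carbocycle, then mesylation and elimination to the enone.
- Stereochemistry: the side-chain methine (S) is carried over from the lactone. C6 (R) and C4 (R) are created together in the ring closure (ligand-controlled aldehyde face, chair with the arm equatorial, anti addition of methanol). The C2 carbinol centre is temporary.

Key step: step 7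

Remark on the chemistry: (S)-4-methyldihydrofuran-2(3H)-one is taken as purchasable in enantiopure form and 3,4-dimethoxyphenylmagnesium bromide as its commercial THF solution; allyl = prop-2-en-1-yl.

**Route**

Step 1
Reactants: 1 (S)-4-methyldihydrofuran-2(3H)-one; 2 allyl bromide
Product: 4 (S)-3,3-diallyl-4-methyldihydrofuran-2(3H)-one, via trans monoallyl lactone 3 (not isolated)
Conditions: LiN(iPr)2 (1.1 equiv), THF, −78 °C; 2 (1.1 equiv), −78 to −30 °C; then LiN(iPr)2 (1.2 equiv), −78 °C; 2 (1.5 equiv), DMPU, −78 to 0 °C
Reagents that add atoms: allyl bromide (2), C=CCBr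
Why: Two consecutive lithium enolate alkylations at the only enolisable carbon of the lactone (the first allyl group enters trans to the C4 methyl, the second removes that centre) build the quaternary carbon, while C4 carries no acidic hydrogen and keeps its configuration.

Step 2
Reactants: 4 (S)-3,3-diallyl-4-methyldihydrofuran-2(3H)-one; 5 1,3-dithiane
Product: 7 (3S)-2,2-diallyl-1-(1,3-dithian-2-yl)-4-hydroxy-3-methylbutan-1-one, via 2-lithio-1,3-dithiane 6 (not isolated)
Conditions: 5 (2.3 equiv), n-BuLi (2.2 equiv), THF, −30 °C; then 4, −78 to −20 °C; aq NH4Cl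
Reagents that add atoms: 1,3-dithiane (5), C1CSCSC1
Why: Corey–Seebach acyl-anion addition to a lactone, in which the dithiane anion attacks the lactone carbonyl, the ring opens to the keto alkoxide and the acidic 2-acyl-dithiane is deprotonated by the second equivalent so that no second addition follows; no stereocentre is touched.

Step 3
Reactants: 7 (3S)-2,2-diallyl-1-(1,3-dithian-2-yl)-4-hydroxy-3-methylbutan-1-one
Product: 8 (2S)-3,3-diallyl-4-(1,3-dithian-2-yl)-2-methyl-4-oxobutanal
Conditions: SO3·pyridine (3 equiv), DMSO, iPr2NEt, CH2Cl2, 0 °C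
Reagents that add atoms: none
Why: Parikh–Doering oxidation (activated DMSO) takes the primary alcohol to the aldehyde without attacking the thioacetal sulfur and, run cold with a hindered amine, should leave the methine next to the new aldehyde unepimerised.

Step 4
Reactants: 8 (2S)-3,3-diallyl-4-(1,3-dithian-2-yl)-2-methyl-4-oxobutanal; 9 3,4-dimethoxyphenylmagnesium bromide
Product: 10 (3S)-2,2-diallyl-4-(3,4-dimethoxyphenyl)-1-(1,3-dithian-2-yl)-4-hydroxy-3-methylbutan-1-one (both C4 epimers)
Conditions: 9 (1.3 equiv, THF solution), THF, −78 °C; aq NH4Cl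
Reagents that add atoms: 3,4-dimethoxyphenylmagnesium bromide (9), COc1ccc([Mg]Br)cc1OC
Why: Grignard 1,2-addition at −78 °C, where the aldehyde should react far faster than the ketone shielded by the quaternary carbon and the dithiane; the new carbinol centre forms as a mixture that is erased in step 5.

Step 5
Reactants: 10 (3S)-2,2-diallyl-4-(3,4-dimethoxyphenyl)-1-(1,3-dithian-2-yl)-4-hydroxy-3-methylbutan-1-one
Product: 11 (3S)-2,2-diallyl-4-(3,4-dimethoxyphenyl)-1-(1,3-dithian-2-yl)-3-methylbutane-1,4-dione
Conditions: SO3·pyridine (3 equiv), DMSO, iPr2NEt, CH2Cl2, 0 °C to rt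
Reagents that add atoms: none
Why: Parikh–Doering oxidation of the benzylic alcohol gives the aryl ketone under conditions too weakly basic to enolise the hindered methine between the ketone and the quaternary carbon.

Step 6
Reactants: 11 (3S)-2,2-diallyl-4-(3,4-dimethoxyphenyl)-1-(1,3-dithian-2-yl)-3-methylbutane-1,4-dione
Product: 12 (4S)-3,3-diallyl-5-(3,4-dimethoxyphenyl)-4-methyl-2,5-dioxopentanal
Conditions: PhI(OCOCF3)2 (1.5 equiv), MeCN/H2O (9:1), 0 °C; then toluene azeotrope, used at once
Reagents that add atoms: water, O
Why: Oxidative dithiane hydrolysis with a hypervalent iodine reagent (sulfur is oxidised, water adds to the thionium ion and the carbonyl is released) is fast in aqueous acetonitrile and is known to spare terminal alkenes and ketones.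

Step 7
Reactants: 12 (4S)-3,3-diallyl-5-(3,4-dimethoxyphenyl)-4-methyl-2,5-dioxopentanal; 13 methanol
Product: 14 (2R,4R,6R)-6-allyl-6-[(2S)-1-(3,4-dimethoxyphenyl)-1-oxopropan-2-yl]-2-hydroxy-4-methoxycyclohexan-1-one
Conditions: [Cu((R,R)-tBu-box)](SbF6)2 (10 mol %; tBu-box = 2,2'-(propane-2,2-diyl)bis(4-tert-butyl-4,5-dihydrooxazole)), MeOH (3 equiv), CH2Cl2, −20 °C to rt
Reagents that add atoms: methanol (13), CO
Why: Proposed new method: the divalent copper centre chelates the two adjacent carbonyl oxygens of 12, the CH2 terminus (C3) of one allyl group attacks the activated aldehyde carbon C2, and methanol adds to C4 from the face opposite to the new C2–C3 bond as positive charge builds there, after which the oxonium proton passes to the copper alkoxide and 14 leaves the metal; the closest known reaction types are bis(oxazoline)copper-catalysed glyoxylate-ene reactions of unactivated alkenes and Lewis-acid Prins cyclisations that end by halide or solvent capture. The six-membered ring closes endo with respect to the alkene (C3 and C4 both in the ring, 6-endo-trig) and exo with respect to the carbonyl, through a chair in which the chelated C2–O bond stays near the plane of the C1 carbonyl and therefore ends equatorial. C2 is set by the ligand, whose tert-butyl groups are expected to leave the Re face of the aldehyde open; C6 is set by relay, because with that face fixed only the allyl group that lets the bulky aroylethyl arm sit equatorial (spectator allyl axial) can reach C2 in a chair; C4 is set by the anti addition, which places the methoxy group equatorial and cis to both the C2 hydroxyl and the arm. The step therefore needs group selectivity between the two diastereotopic allyl groups, which the catalyst supplies through the chair and which the (S)-methine may reinforce or oppose (the (S,S) complex is the control experiment), and it needs methanol capture to outrun proton loss, which is plausible because a concerted ene transfer would have to take hydrogen from the in-ring C5 and cannot be reached from the chair. The methyl hemiacetal that 12 forms reversibly with methanol is expected to be a resting state only, since its ionisation to an oxocarbenium ion is disfavoured by the adjacent ketone.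

Step 8
Reactants: 14 (2R,4R,6R)-6-allyl-6-[(2S)-1-(3,4-dimethoxyphenyl)-1-oxopropan-2-yl]-2-hydroxy-4-methoxycyclohexan-1-one
Product: 15 (2R,4R,6R)-6-allyl-6-[(2S)-1-(3,4-dimethoxyphenyl)-1-oxopropan-2-yl]-4-methoxy-2-(methanesulfonyloxy)cyclohexan-1-one
Conditions: MsCl (1.3 equiv), Et3N, CH2Cl2, −10 °C
Reagents that add atoms: methanesulfonyl chloride, CS(=O)(=O)Cl
Why: Sulfonylation of the secondary carbinol (sulfene from MsCl and Et3N) turns the C2 hydroxyl into a leaving group with retention, the hindered methine and the methyl ether being inert at −10 °C.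

Step 9
Reactants: 15 (2R,4R,6R)-6-allyl-6-[(2S)-1-(3,4-dimethoxyphenyl)-1-oxopropan-2-yl]-4-methoxy-2-(methanesulfonyloxy)cyclohexan-1-one
Product: 17 (4R,6R)-6-allyl-6-[(2S)-1-(3,4-dimethoxyphenyl)-1-oxopropan-2-yl]-4-methoxycyclohex-2-en-1-one, via axial bromo ketone 16 (not isolated)
Conditions: LiBr (3 equiv), Li2CO3 (3 equiv), DMF, 100 °C
Reagents that add atoms: none
Why: Bromide displaces the equatorial α-keto mesylate by SN2 with inversion and the resulting axial bromide loses HBr by anti-periplanar E2 with the axial C3 hydrogen (LiBr/Li2CO3 dehydrohalogenation of an α-halo ketone); C6 is quaternary, so the double bond can only form between C2 and C3, and the C4 and C6 centres are not involved.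

**Compound list**

1 | (S)-4-methyldihydrofuran-2(3H)-one | O=C1C[C@H](C)CO1 | starting material
2 | allyl bromide | C=CCBr | starting material
3 | (3S,4S)-3-allyl-4-methyldihydrofuran-2(3H)-one (trans monoallyl lactone, formed in the flask) | O=C1[C@@H](CC=C)[C@H](C)CO1 | intermediate
4 | (S)-3,3-diallyl-4-methyldihydrofuran-2(3H)-one | O=C1C(CC=C)(CC=C)[C@H](C)CO1 | intermediate
5 | 1,3-dithiane | C1CSCSC1 | starting material
6 | 2-lithio-1,3-dithiane (formed in the flask) | [Li]C1SCCCS1 | intermediate
7 | (3S)-2,2-diallyl-1-(1,3-dithian-2-yl)-4-hydroxy-3-methylbutan-1-one (may sit partly as its cyclic hemiketal) | OC[C@@H](C)C(CC=C)(CC=C)C(=O)C1SCCCS1 | intermediate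
8 | (2S)-3,3-diallyl-4-(1,3-dithian-2-yl)-2-methyl-4-oxobutanal | O=C[C@@H](C)C(CC=C)(CC=C)C(=O)C1SCCCS1 | intermediate
9 | 3,4-dimethoxyphenylmagnesium bromide | COc1ccc([Mg]Br)cc1OC | starting material
10 | (3S)-2,2-diallyl-4-(3,4-dimethoxyphenyl)-1-(1,3-dithian-2-yl)-4-hydroxy-3-methylbutan-1-one (both C4 epimers) | COc1ccc(C(O)[C@@H](C)C(CC=C)(CC=C)C(=O)C2SCCCS2)cc1OC | intermediate
11 | (3S)-2,2-diallyl-4-(3,4-dimethoxyphenyl)-1-(1,3-dithian-2-yl)-3-methylbutane-1,4-dione | COc1ccc(C(=O)[C@@H](C)C(CC=C)(CC=C)C(=O)C2SCCCS2)cc1OC | intermediate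
12 | (4S)-3,3-diallyl-5-(3,4-dimethoxyphenyl)-4-methyl-2,5-dioxopentanal | C=CCC(CC=C)([C@H](C)C(=O)c1ccc(OC)c(OC)c1)C(=O)C=O | intermediate
13 | methanol | CO | starting material
14 | (2R,4R,6R)-6-allyl-6-[(2S)-1-(3,4-dimethoxyphenyl)-1-oxopropan-2-yl]-2-hydroxy-4-methoxycyclohexan-1-one (ring numbered from the carbonyl through the carbinol carbon) | C=CC[C@]1([C@H](C)C(=O)c2ccc(OC)c(OC)c2)C[C@@H](OC)C[C@@H](O)C1=O | intermediate
15 | (2R,4R,6R)-6-allyl-6-[(2S)-1-(3,4-dimethoxyphenyl)-1-oxopropan-2-yl]-4-methoxy-2-(methanesulfonyloxy)cyclohexan-1-one | C=CC[C@]1([C@H](C)C(=O)c2ccc(OC)c(OC)c2)C[C@@H](OC)C[C@@H](OS(C)(=O)=O)C1=O | intermediate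
16 | (2S,4R,6R)-6-allyl-2-bromo-6-[(2S)-1-(3,4-dimethoxyphenyl)-1-oxopropan-2-yl]-4-methoxycyclohexan-1-one (axial bromide, formed in the flask) | C=CC[C@]1([C@H](C)C(=O)c2ccc(OC)c(OC)c2)C[C@@H](OC)C[C@H](Br)C1=O | intermediate
17 | (4R,6R)-6-allyl-6-[(2S)-1-(3,4-dimethoxyphenyl)-1-oxopropan-2-yl]-4-methoxycyclohex-2-en-1-one | C=CC[C@]1([C@H](C)C(=O)c2ccc(OC)c(OC)c2)C[C@@H](OC)C=CC1=O | target

**Count**

Total steps: 9. Longest linear sequence: 9 steps (1 to 17).

**Steps most likely to fail**

1. Step 7 (proposed new method). What may go wrong: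
- proton loss from C3 or C5 of the developing cation, giving ring alkenes in place of the methyl ether;
- slowing of the catalyst by methanol or by hemiacetal formation;
- weak discrimination between the two allyl groups if ligand and (S)-methine are mismatched;
- capture of C4 by the aryl ketone oxygen from the chair with the arm axial.

Fallback with known chemistry (solvolytic Prins cyclisation ended by formate, methyl ether made last): setting out from 12, stirring in HCO2H at room temperature should give the hydroxy formate F1 through the same chair. There is no reagent control over which allyl group reacts, so the wanted diastereomer would have to be separated. MsCl/Et3N then gives the formate mesylate F2. LiBr/Li2CO3 in DMF gives, through the bromo formate F3, the enone formate F4. KHCO3 in MeOH removes the formyl group to give the hydroxy enone F5. Ag2O/MeI methylates the allylic alcohol, which returns to the route at 17.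

2. Step 2. What may go wrong: slow attack of the bulky dithiane anion on a lactone carbonyl flanked by the quaternary carbon, with recovery of 4 or reversal on warming.

Fallback (addition at the aldehyde oxidation level in place of acylation): setting out from 4, iBu2AlH in CH2Cl2 at −78 °C gives the lactol F6. An excess of 6 adds to its open hydroxy aldehyde form to give the dithianyl diol F7. Oxidation of both hydroxyl groups with SO3·pyridine/DMSO/iPr2NEt returns to the route at 8.

3. Step 9. What may go wrong:
- slow bromide entry at C2 along the axial direction, syn to the axial allyl group on C6;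
- epimerisation of the methine next to the aryl ketone by carbonate at 100 °C;
- loss of methanol from C4 of the product.

Fallback (reductive removal of the C2 oxygen by electron transfer, then dehydrogenation, in place of substitution and E2): setting out from 15, SmI2 in THF/MeOH at −78 °C cleaves the α-keto C–O bond to give the methoxy ketone F8. LiN(iPr)2/TMSCl at −78 °C removes the unhindered C2 hydrogen kinetically and gives the silyl enol ether F9. Pd(OAc)2 in MeCN (Saegusa–Ito oxidation) returns to the route at 17.

**Further compounds**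

F1 | step 7 | (2R,4R,6R)-6-allyl-6-[(2S)-1-(3,4-dimethoxyphenyl)-1-oxopropan-2-yl]-4-(formyloxy)-2-hydroxycyclohexan-1-one | C=CC[C@]1([C@H](C)C(=O)c2ccc(OC)c(OC)c2)C[C@@H](OC=O)C[C@@H](O)C1=O
F2 | step 7 | (2R,4R,6R)-6-allyl-6-[(2S)-1-(3,4-dimethoxyphenyl)-1-oxopropan-2-yl]-4-(formyloxy)-2-(methanesulfonyloxy)cyclohexan-1-one | C=CC[C@]1([C@H](C)C(=O)c2ccc(OC)c(OC)c2)C[C@@H](OC=O)C[C@@H](OS(C)(=O)=O)C1=O
F3 | step 7 | (2S,4R,6R)-6-allyl-2-bromo-6-[(2S)-1-(3,4-dimethoxyphenyl)-1-oxopropan-2-yl]-4-(formyloxy)cyclohexan-1-one | C=CC[C@]1([C@H](C)C(=O)c2ccc(OC)c(OC)c2)C[C@@H](OC=O)C[C@H](Br)C1=O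
F4 | step 7 | (4R,6R)-6-allyl-6-[(2S)-1-(3,4-dimethoxyphenyl)-1-oxopropan-2-yl]-4-(formyloxy)cyclohex-2-en-1-one | C=CC[C@]1([C@H](C)C(=O)c2ccc(OC)c(OC)c2)C[C@@H](OC=O)C=CC1=O
F5 | step 7 | (4R,6R)-6-allyl-6-[(2S)-1-(3,4-dimethoxyphenyl)-1-oxopropan-2-yl]-4-hydroxycyclohex-2-en-1-one | C=CC[C@]1([C@H](C)C(=O)c2ccc(OC)c(OC)c2)C[C@@H](O)C=CC1=O
F6 | step 2 | (4S)-3,3-diallyl-4-methyltetrahydrofuran-2-ol (anomer mixture) | OC1C(CC=C)(CC=C)[C@H](C)CO1
F7 | step 2 | (3S)-2,2-diallyl-1-(1,3-dithian-2-yl)-3-methylbutane-1,4-diol (both C1 epimers) | OC[C@@H](C)C(CC=C)(CC=C)C(O)C1SCCCS1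
F8 | step 9 | (4S,6R)-6-allyl-6-[(2S)-1-(3,4-dimethoxyphenyl)-1-oxopropan-2-yl]-4-methoxycyclohexan-1-one (same spatial arrangement as 14; the C4 descriptor changes with the priorities) | C=CC[C@]1([C@H](C)C(=O)c2ccc(OC)c(OC)c2)C[C@@H](OC)CCC1=O
F9 | step 9 | {[(4S,6R)-6-allyl-6-[(2S)-1-(3,4-dimethoxyphenyl)-1-oxopropan-2-yl]-4-methoxycyclohex-1-en-1-yl]oxy}trimethylsilane | C=CC[C@]1([C@H](C)C(=O)c2ccc(OC)c(OC)c2)C[C@@H](OC)CC=C1O[Si](C)(C)C
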